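**Retrosynthetic overview**
1. Target 25 ⇐ face-selective epoxidation of the C10 vinyl group (C1–O bond); the C15 aldehyde ⇐ SeO2 oxidation of an isopropenyl group; the C9 ester ⇐ acylation.
2. α-Methylene lactone ⇐ Pd cyclocarbonylation of a trans-7-ethynyl-8-ol; 6β-OH ⇐ Nef reaction of a C6 nitro group, then bulky hydride.
3. C9–O and the C10 quaternary centre ⇐ C8–OH-directed epoxidation of a 10-vinyl-9-ene and anti opening of that oxirane at C10 by AlMe3.
4. Cyclohexene carbaldehyde ⇐ two amine-catalysed Michael additions plus an aldol condensation joining silyloxyacetaldehyde 9, nitroenyne 5 and dienal 8.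
5. Ring order: carbocycle (step 4), transient 9,10-oxirane (step 6, opened in step 7), γ-lactone (step 10), C1–C2 oxirane (step 13).

Assumption: intermediates carry the atom numbers of the target (ring C5–C10; C1/C2 on C10; C3/C4/C15 on C5; C11–C13 on C7; C14 = methyl on C10); β is the ring face of the C7 side chain and the C10 methyl, α the opposite face; the target is taken as the open hydroxy-enal drawn.

**Route**

Step 1
Reactants: 1 3-(trimethylsilyl)prop-2-ynal; 2 nitromethane
Product: 5 (E)-trimethyl(4-nitrobut-3-en-1-yn-1-yl)silane, via nitro alcohol 3 (not isolated), via mesylate 4 (not isolated)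
Conditions: Et3N (cat.), THF, 0 °C; then MsCl, Et3N, CH2Cl2, −20 to 0 °C
Reagents that add atoms: none
Why: Henry (nitroaldol) addition followed by E1cB elimination of the mesylate gives the conjugated nitroenyne as the thermodynamically favoured E isomer; no stereocentre is formed.

Step 2
Reactants: 6 methacrolein; 7 (triphenylphosphoranylidene)acetaldehyde
Product: 8 (E)-4-methylpenta-2,4-dienal
Conditions: toluene, 60 °C (6 in excess)
Reagents that add atoms: none
Why: Wittig olefination with a stabilised ylide is E-selective, and the excess of 6 suppresses a second homologation.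

Step 3
Reactants: 9 (tert-butyldimethylsilyloxy)acetaldehyde; 5 (E)-trimethyl(4-nitrobut-3-en-1-yn-1-yl)silane
Product: 10 (2R,3S)-2-(tert-butyldimethylsilyloxy)-3-(nitromethyl)-5-(trimethylsilyl)pent-4-ynal
Conditions: (S)-2-[diphenyl(trimethylsilyloxy)methyl]pyrrolidine (10 mol%), PhCO2H (10 mol%), toluene, 0 °C
Reagents that add atoms: none
Why: Hayashi–Jørgensen enamine Michael addition: the (S)-catalyst shields one face of the E-enamine of 9, which adds 1,4 to the nitroenyne through the acyclic synclinal transition state to give the syn adduct, setting C8 (R, oxygen on the α face) and C7 (S, alkynyl on the β face).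

Step 4
Reactants: 10 (2R,3S)-nitro aldehyde; 8 (E)-4-methylpenta-2,4-dienal
Product: 13 5β-isopropenyl-6α-nitro-7β-(trimethylsilylethynyl)-8α-(tert-butyldimethylsilyloxy)cyclohex-9-ene-10-carbaldehyde, via Michael adduct 11 (not isolated), via aldol 12 (not isolated)
Conditions: (R)-2-[diphenyl(trimethylsilyloxy)methyl]pyrrolidine (20 mol%), PhCO2H (20 mol%), toluene, 0 °C to rt
Reagents that add atoms: none
Why: Iminium-activated nitro-Michael addition followed by enamine aldol condensation (the second half of an Enders-type cascade): nitroalkanes add 1,4 to dienal iminium ions, and the (R)-catalyst directs the nitronate to the face of C5 that places the isopropenyl group β, cis to the C7 substituent (the (S)-catalyst of step 3 would give the trans isomer); the C6 nitro centre is erased in step 8.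

Step 5
Reactants: 13 cyclohexene carbaldehyde
Product: 15 5β-isopropenyl-6α-nitro-7β-(trimethylsilylethynyl)-10-vinylcyclohex-9-en-8α-ol, via silyl ether diene 14 (not isolated)
Conditions: Ph3PCH3Br, KN(SiMe3)2 (2.5 equiv each), THF, −78 to 0 °C; then HF·pyridine, THF, 0 °C
Reagents that add atoms: methyltriphenylphosphonium bromide, C[P+](c1ccccc1)(c1ccccc1)c1ccccc1.[Br-]
Why: Wittig methylenation of the enal gives the 1,3-diene (excess ylide because the nitro group is deprotonated and returns on work-up), and HF·pyridine cleaves the secondary silyl ether while the C-silyl alkyne stays.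

Step 6
Reactants: 15 dienol
Product: 16 9α,10α-epoxy-5β-isopropenyl-6α-nitro-7β-(trimethylsilylethynyl)-10-vinylcyclohexan-8α-ol
Conditions: VO(acac)2 (5 mol%), t-BuOOH, CH2Cl2, 0 °C
Reagents that add atoms: tert-butyl hydroperoxide, CC(C)(C)OO
Why: Vanadium-catalysed hydroxyl-directed (Sharpless-type) epoxidation: the peroxo complex bound to the C8 alkoxide delivers oxygen only to the adjacent C9=C10 bond on the α face, syn to the hydroxyl, which fixes the C9–O configuration and leaves the isolated isopropenyl and the distal vinyl group untouched.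

Step 7
Reactants: 16 epoxy alcohol
Product: 17 5β-isopropenyl-10β-methyl-6α-nitro-7β-(trimethylsilylethynyl)-10α-vinylcyclohexane-8α,9α-diol
Conditions: AlMe3 (5 equiv), CH2Cl2/hexane, −40 to 0 °C
Reagents that add atoms: trimethylaluminium, C[Al](C)C
Why: Organoaluminium opening of a 2,3-epoxy alcohol at C3: methyl attacks the tertiary allylic C10 anti to the oxirane oxygen in the trans-diaxial (Fürst–Plattner) sense, so C10 receives a β-methyl with the vinyl group α and C9 keeps its α-hydroxyl.

Step 8
Reactants: 17 nitro diol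
Product: 19 7β-ethynyl-8α,9α-dihydroxy-5β-isopropenyl-10β-methyl-10α-vinylcyclohexan-6-one, via sodium nitronate 18 (not isolated)
Conditions: NaOMe, MeOH, 0 °C; then TiCl3, NH4OAc, H2O/MeOH, 0 °C to rt
Reagents that add atoms: water, O
Why: Methoxide removes the alkynyl silyl group and forms the nitronate, whose McMurry (TiCl3) Nef reaction gives the ketone under buffered conditions that leave the diequatorial C5 and C7 centres and the alkenes alone.

Step 9
Reactants: 19 ketone
Product: 20 7β-ethynyl-5β-isopropenyl-10β-methyl-10α-vinylcyclohexane-6β,8α,9α-triol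
Conditions: LiBH(s-Bu)3 (4 equiv), THF, −78 °C
Reagents that add atoms: none
Why: Bulky-hydride reduction: LiBH(s-Bu)3 attacks the ketone equatorially from the α face, the β face being blocked by the axial C10 methyl, to give the axial 6β-alcohol.

Step 10
Reactants: 20 triol
Product: 21 6β,9α-dihydroxy-5β-isopropenyl-10β-methyl-10α-vinyl 8α,12-olide with 11(13)-methylene
Conditions: PdI2 (5 mol%), PBu3 (10 mol%), CO (7 atm), MeCN, 75 °C
Reagents that add atoms: carbon monoxide, [C-]#[O+]
Why: Norton cyclocarbonylation of a homopropargylic alcohol: the alkoxycarbonyl–palladium species formed at the unhindered equatorial 8-OH adds cis across the trans-disposed alkyne and closes the trans-fused α-methylene-γ-butyrolactone, whereas 6-OH is shielded by the syn-axial methyl and two flanking branches and 9-OH could only give a six-membered ring.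

Step 11
Reactants: 21 lactone diol
Product: 22 9α-isobutyryloxy-6β-hydroxy-5β-isopropenyl-10β-methyl-10α-vinyl 8α,12-olide
Conditions: (i-PrCO)2O (1.2 equiv), DMAP (cat.), pyridine, CH2Cl2, 0 °C
Reagents that add atoms: isobutyric anhydride, CC(C)C(=O)OC(=O)C(C)C
Why: DMAP-catalysed acylation: 9-OH is the more accessible of the two axial alcohols, because 6-OH is syn-axial to the C10 methyl and flanked by two branched carbons.

Step 12
Reactants: 22 isobutyrate
Product: 24 15-oxo enal (C5 bears C(=CH2)CHO) with the C10 vinyl group intact, via allylic alcohol 23 (not isolated)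
Conditions: SeO2 (1.5 equiv), pyridine, 1,4-dioxane, 70 °C
Reagents that add atoms: selenium dioxide, O=[Se]=O
Why: Riley allylic oxidation (ene reaction, then [2,3]-shift) converts the methyl of the only electron-rich alkene with reactive allylic hydrogens into the aldehyde; the vinyl group has no allylic hydrogen and the lactone methylene is electron-poor.

Step 13
Reactants: 24 enal
Product: 25 target CNP0519565.1
Conditions: Ti(OiPr)4 (10 mol%), chiral salalen ligand (12 mol%; the antipode that gives (R)-1,2-epoxyalkanes from 1-alkenes), 30% aq. H2O2 (1.5 equiv), CH2Cl2, rt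
Reagents that add atoms: hydrogen peroxide, OO
Why: Proposed new method: a titanium salalen hydroperoxo species (Ti–OOH activated by the ligand N–H hydrogen bond) is an electrophilic oxygen donor that should epoxidise the only electron-rich alkene, the neopentylic vinyl group, while the enal and lactone methylenes are deactivated and no peracid is present to attack the aldehyde, and the chiral cis-β ligand pocket should override the weak bias of the quaternary centre to give the (1R)-oxirane; the closest known reaction is the titanium salalen/H2O2 asymmetric epoxidation of unhindered, non-conjugated terminal alkenes, which has not been shown for a vinyl group on a quaternary carbon or for catalyst-controlled diastereoselection in such a polyfunctional substrate.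

**Compound list**

1 | 3-(trimethylsilyl)prop-2-ynal | C[Si](C)(C)C#CC=O | starting material
2 | nitromethane | C[N+](=O)[O-] | starting material
3 | 1-nitro-4-(trimethylsilyl)but-3-yn-2-ol (racemic) | C[Si](C)(C)C#CC(O)C[N+](=O)[O-] | intermediate
4 | 1-nitro-4-(trimethylsilyl)but-3-yn-2-yl methanesulfonate (racemic) | C[Si](C)(C)C#CC(OS(C)(=O)=O)C[N+](=O)[O-] | intermediate
5 | (E)-trimethyl(4-nitrobut-3-en-1-yn-1-yl)silane | C[Si](C)(C)C#C/C=C/[N+](=O)[O-] | intermediate
6 | methacrolein | CC(=C)C=O | starting material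
7 | (triphenylphosphoranylidene)acetaldehyde | O=CC=P(c1ccccc1)(c1ccccc1)c1ccccc1 | starting material
8 | (E)-4-methylpenta-2,4-dienal | CC(=C)/C=C/C=O | intermediate
9 | (tert-butyldimethylsilyloxy)acetaldehyde | CC(C)(C)[Si](C)(C)OCC=O | starting material
10 | (2R,3S)-2-[(tert-butyldimethylsilyl)oxy]-3-(nitromethyl)-5-(trimethylsilyl)pent-4-ynal | O=C[C@H](O[Si](C)(C)C(C)(C)C)[C@H](C[N+](=O)[O-])C#C[Si](C)(C)C | intermediate
11 | open-chain Michael adduct: 2-silyloxy-4-nitro-5-isopropenyl-3-(trimethylsilylethynyl)heptanedial, C8 and C7 as in 10, isopropenyl carbon as in 13, both nitro epimers | O=C[C@H](O[Si](C)(C)C(C)(C)C)[C@@H](C#C[Si](C)(C)C)C([N+](=O)[O-])[C@@H](C(C)=C)CC=O | intermediate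
12 | cyclic aldol: 9-hydroxy-5β-isopropenyl-6-nitro-7β-(trimethylsilylethynyl)-8α-(tert-butyldimethylsilyloxy)cyclohexane-10-carbaldehyde (mixture at C6, C9, C10) | [C@@H]1(C(C)=C)C([N+](=O)[O-])[C@H](C#C[Si](C)(C)C)[C@@H](O[Si](C)(C)C(C)(C)C)C(O)C1C=O | intermediate
13 | 5β-isopropenyl-6α-nitro-7β-[(trimethylsilyl)ethynyl]-8α-(tert-butyldimethylsilyloxy)cyclohex-9-ene-10-carbaldehyde (major C6 epimer shown) | [C@@H]1(C(C)=C)[C@@H]([N+](=O)[O-])[C@H](C#C[Si](C)(C)C)[C@@H](O[Si](C)(C)C(C)(C)C)C=C1C=O | intermediate
14 | 10-vinyl diene from 13, 8α-silyl ether | [C@@H]1(C(C)=C)[C@@H]([N+](=O)[O-])[C@H](C#C[Si](C)(C)C)[C@@H](O[Si](C)(C)C(C)(C)C)C=C1C=C | intermediate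
15 | 5β-isopropenyl-6α-nitro-7β-[(trimethylsilyl)ethynyl]-10-vinylcyclohex-9-en-8α-ol | [C@@H]1(C(C)=C)[C@@H]([N+](=O)[O-])[C@H](C#C[Si](C)(C)C)[C@@H](O)C=C1C=C | intermediate
16 | 9α,10α-epoxide of 15 (oxirane syn to 8α-OH) | [C@@H]1(C(C)=C)[C@@H]([N+](=O)[O-])[C@H](C#C[Si](C)(C)C)[C@@H](O)[C@H]2O[C@]21C=C | intermediate
17 | 5β-isopropenyl-10β-methyl-6α-nitro-7β-[(trimethylsilyl)ethynyl]-10α-vinylcyclohexane-8α,9α-diol | [C@@H]1(C(C)=C)[C@@H]([N+](=O)[O-])[C@H](C#C[Si](C)(C)C)[C@@H](O)[C@@H](O)[C@@]1(C)C=C | intermediate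
18 | sodium nitronate of the desilylated nitro diol | [C@@H]1(C(C)=C)C(=[N+]([O-])[O-])[C@H](C#C)[C@@H](O)[C@@H](O)[C@@]1(C)C=C.[Na+] | intermediate
19 | 7β-ethynyl-8α,9α-dihydroxy-5β-isopropenyl-10β-methyl-10α-vinylcyclohexan-6-one | [C@@H]1(C(C)=C)C(=O)[C@H](C#C)[C@@H](O)[C@@H](O)[C@@]1(C)C=C | intermediate
20 | 7β-ethynyl-5β-isopropenyl-10β-methyl-10α-vinylcyclohexane-6β,8α,9α-triol | [C@@H]1(C(C)=C)[C@H](O)[C@H](C#C)[C@@H](O)[C@@H](O)[C@@]1(C)C=C | intermediate
21 | trans-fused 8α,12-olide with 11(13)-methylene, 6β-OH, 9α-OH, 5β-isopropenyl, 10β-methyl, 10α-vinyl | [C@@H]1(C(C)=C)[C@H](O)[C@@H]2C(=C)C(=O)O[C@H]2[C@@H](O)[C@@]1(C)C=C | intermediate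
22 | 9α-isobutyrate of 21 | [C@@H]1(C(C)=C)[C@H](O)[C@@H]2C(=C)C(=O)O[C@H]2[C@@H](OC(=O)C(C)C)[C@@]1(C)C=C | intermediate
23 | 15-hydroxy compound (C5 bears C(=CH2)CH2OH) | [C@@H]1(C(=C)CO)[C@H](O)[C@@H]2C(=C)C(=O)O[C@H]2[C@@H](OC(=O)C(C)C)[C@@]1(C)C=C | intermediate
24 | 15-oxo compound (C5 bears C(=CH2)CHO), 10α-vinyl | [C@@H]1(C(=C)C=O)[C@H](O)[C@@H]2C(=C)C(=O)O[C@H]2[C@@H](OC(=O)C(C)C)[C@@]1(C)C=C | intermediate
25 | CNP0519565.1: (1R)-1,2-epoxide of 24 | C=C1C(=O)O[C@@H]2[C@@H]1[C@@H](O)[C@@H](C(=C)C=O)[C@](C)([C@@H]1CO1)[C@@H]2OC(=O)C(C)C | target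

**Step count and risks**

Total: 13 steps. Longest linear sequence: 12 steps (1, 3–13); step 2 makes the second partner.

The three steps most likely to fail are 4, 11 and 13.

Step 4 (1,6- instead of 1,4-addition to the dienal, or poor catalyst control at C5). The fallback sets out from 10 and returns at 13. Triethyl phosphonoacetate and 6 are condensed (TiCl4, pyridine) to ethyl 2-(diethoxyphosphoryl)-4-methylpenta-2,4-dienoate F1. With Cs2CO3, the nitronate of 10 adds to this doubly activated alkene and the phosphonate anion closes the ring by intramolecular Horner–Wadsworth–Emmons olefination onto the C9 aldehyde. This gives the cyclohexene ethyl ester F2, whose C5 and C6 centres should equilibrate to the all-equatorial isomer by retro-Michael/Michael under the basic conditions. Reduction with i-Bu2AlH gives the allylic alcohol F3, and MnO2 oxidation gives 13.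

Step 11 (acylation at O6 instead of O9). The fallback sets out from 20 and returns at 22. Triol 20 and trimethyl orthoisobutyrate (cat. camphorsulfonic acid) give the cyclic 8,9-orthoester F4, which only the cis-1,2-diol can form. Mild aqueous acetic acid opens it to the axial ester, the 9-isobutyrate F5, with the equatorial 8-OH free. Cyclocarbonylation of F5 (PdI2, PBu3, CO) then gives 22 directly.

Step 13 (the proposed catalyst-controlled epoxidation gives low conversion or low facial selectivity). The fallback sets out from 24 and returns at 25. mCPBA (NaHCO3, CH2Cl2) epoxidises the vinyl group without facial control to the C1-epimer mixture F6. Hydrolytic kinetic resolution with the (R,R)-configured [N,N′-bis(3,5-di-tert-butylsalicylidene)-1,2-cyclohexanediaminato]cobalt acetate and 0.55 equiv of water hydrolyses the (1S)-epimer to the diol F7, which is removed by chromatography, and leaves 25.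

**Further compounds**

F1 | step 4 | ethyl 2-(diethoxyphosphoryl)-4-methylpenta-2,4-dienoate | CCOC(=O)C(=CC(C)=C)P(=O)(OCC)OCC
F2 | step 4 | ethyl 5β-isopropenyl-6α-nitro-7β-[(trimethylsilyl)ethynyl]-8α-(tert-butyldimethylsilyloxy)cyclohex-9-ene-10-carboxylate | [C@@H]1(C(C)=C)[C@@H]([N+](=O)[O-])[C@H](C#C[Si](C)(C)C)[C@@H](O[Si](C)(C)C(C)(C)C)C=C1C(=O)OCC
F3 | step 4 | 10-(hydroxymethyl) analogue of 13 (allylic alcohol) | [C@@H]1(C(C)=C)[C@@H]([N+](=O)[O-])[C@H](C#C[Si](C)(C)C)[C@@H](O[Si](C)(C)C(C)(C)C)C=C1CO
F4 | step 11 | cyclic 8α,9α-(methoxy)(isopropyl)orthoester of triol 20 | [C@@H]1(C(C)=C)[C@H](O)[C@H](C#C)[C@H]2OC(OC)(C(C)C)O[C@H]2[C@@]1(C)C=C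
F5 | step 11 | 9α-isobutyrate of triol 20 (6β-OH and 8α-OH free) | [C@@H]1(C(C)=C)[C@H](O)[C@H](C#C)[C@@H](O)[C@@H](OC(=O)C(C)C)[C@@]1(C)C=C
F6 | step 13 | mixture of the C1 epimers of 25 | C=C1C(=O)O[C@@H]2[C@@H]1[C@@H](O)[C@@H](C(=C)C=O)[C@](C)(C1CO1)[C@@H]2OC(=O)C(C)C
F7 | step 13 | 1,2-diol from the (1S)-epoxide | C=C1C(=O)O[C@@H]2[C@@H]1[C@@H](O)[C@@H](C(=C)C=O)[C@](C)([C@H](O)CO)[C@@H]2OC(=O)C(C)C
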